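1. Retrosynthesis first unmasks the catechol (two MOM ethers), then puts oxygen back on benzylic C4 and lengthens the C2 methyl to a CH2CHO arm; these two groups fold into a bridged lactol.
2. The lactol is cut at its hemiacetal C–O bond, at O1–C2 and at C3–C4. The quaternary ether carbon C2 of the dihydropyran ring lies 1,3 to benzylic C4, so C3, C2 and the C2 methyl are the 3-methyl carbon, C3 and C2 of geranylgeranial, while C4 and O1 are the formyl carbon and phenol oxygen of a salicylaldehyde.
3. Forward, the arene comes from 3,4,5-trimethoxytoluene (formylation, demethylation, 3,4-bis-MOM protection) and the enal from geranylgeraniol (MnO2).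
4. One amine-catalysed domino step joins them: C3–C4 by vinylogous aldol addition, then the pyran ring by O1–C2 oxa-Michael closure, then the temporary lactol ring.
5. Decarbonylation trims the arm to the methyl group, dehydration and selective hydrogenation remove the C4 oxygen, and methanolysis frees the catechol; the side-chain E alkenes come unchanged from geranylgeraniol.
6. The single stereocentre, C2 (S), is set by the chiral diarylprolinol silyl ether in the oxa-Michael step and can no longer reopen once the arm is decarbonylated.

Key step: step 5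

Assumption: the (S)-catalyst is assigned to the (2S) series by analogy with the known domino reaction of salicylaldehydes with β-methyl enals; if a first run shows the opposite sense, the (R)-catalyst is used and nothing else changes.

**Step 1**
Reactants: 1 3,4,5-trimethoxytoluene
Product: 2 2,3,4-trimethoxy-6-methylbenzaldehyde
Conditions: POCl3, DMF, 0 → 80 °C; then H2O
Reagents that add atoms: N,N-dimethylformamide CN(C)C=O; water O
Why: Vilsmeier–Haack formylation; the two free ring positions of 1 are equivalent and activated by ortho and para methoxy groups, so a single aldehyde should result.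

**Step 2**
Reactants: 2 2,3,4-trimethoxy-6-methylbenzaldehyde
Product: 3 2,3,4-trihydroxy-6-methylbenzaldehyde
Conditions: BBr3 (4 equiv), CH2Cl2, −78 °C → rt; then H2O
Reagents that add atoms: none
Why: Lewis-acid cleavage of aryl methyl ethers with BBr3 should remove all three methyl groups while the aldehyde is returned unchanged on hydrolysis.

**Step 3**
Reactants: 3 2,3,4-trihydroxy-6-methylbenzaldehyde
Product: 4 2-hydroxy-3,4-bis(methoxymethoxy)-6-methylbenzaldehyde
Conditions: MOMCl (2.1 equiv), iPr2NEt (2.5 equiv), CH2Cl2, 0 °C → rt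
Reagents that add atoms: chloromethyl methyl ether COCCl
Why: Base-mediated O-alkylation (MOM ether formation); the 2-hydroxyl is held in a hydrogen bond to the formyl group and is the least nucleophilic, as in the known 3,4-bis-protection of 2,3,4-trihydroxyaryl carbonyl compounds, so two equivalents should cap O3 and O4 only.

**Step 4**
Reactants: 5 (2E,6E,10E)-geranylgeraniol
Product: 6 (2E,6E,10E)-geranylgeranial
Conditions: activated MnO2 (15 equiv), hexane, rt
Reagents that add atoms: none
Why: Allylic alcohol oxidation with MnO2 is selective for the allylic carbinol and leaves the isolated trisubstituted alkenes alone; any E/Z leakage at C2 is harmless because step 5 erases that geometry.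

**Step 5**
Reactants: 4 2-hydroxy-3,4-bis(methoxymethoxy)-6-methylbenzaldehyde; 6 (2E,6E,10E)-geranylgeranial
Product: 8 bridged lactol (2S,4S in chroman numbering; both anomers), via hydroxy aldehyde 7 (not isolated)
Conditions: (S)-2-{bis[3,5-bis(trifluoromethyl)phenyl][(triethylsilyl)oxy]methyl}pyrrolidine (30 mol%), PhCO2H (30 mol%), toluene, rt, 3–5 d; 6 in 1.5-fold excess
Reagents that add atoms: none
Why: The amine condenses with 6 to a catalyst-bound dienamine whose terminal CH2 (the former 3-methyl) adds to the hydrogen-bond-activated formyl group of 4 (vinylogous aldol, C3–C4); the regenerated iminium ion is attacked at its β-carbon by the phenol oxygen (oxa-Michael, O1–C2), and hydrolysis releases 7, whose C4 hydroxyl adds to the CH2CHO arm to give 8. The closest known reaction type is the secondary-amine-catalysed domino aldol/oxa-Michael reaction of salicylaldehydes with β-methyl-β-alkyl enals, which gives bridged chroman lactols with a quaternary C2. The dihydropyran ring closes by 6-exo-trig oxa-Michael addition and the lactol ring by 6-exo-trig addition of the C4 hydroxyl to the aldehyde carbonyl. C2 is set by the catalyst, in the sense known for this reaction type; C4 is fixed relative to C2 by the bridge, because only the isomer with the C4 oxygen cis to the arm can lactolise and the reversible steps drain into it; the anomeric carbon is uncontrolled and is excised in step 6. The step needs attack through the methyl terminus of the dienamine and cross-reaction rather than enal self-condensation; the unhindered CH2 terminus, the ortho phenol (which activates the aldehyde and then traps the iminium ion intramolecularly) and the lactol sink should secure this, and both enal geometries converge on the same dienamine.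

**Step 6**
Reactants: 8 bridged lactol
Product: 9 (2S,4S)-7,8-bis(methoxymethoxy)-2,5-dimethyl-2-[(3E,7E)-4,8,12-trimethyltrideca-3,7,11-trien-1-yl]chroman-4-ol
Conditions: RhCl(PPh3)3 (1.2 equiv), PhCN, 130 °C, argon
Reagents that add atoms: none
Why: Tsuji–Wilkinson decarbonylation, in which the lactol reacts through the small equilibrium share of its ring-opened hydroxy aldehyde form, the same species as 7 (formyl C–H oxidative addition to monovalent rhodium, CO extrusion, C–H reductive elimination), as known for aldoses and other lactols; the alkyl–rhodium intermediate has no β-hydrogen because C2 is quaternary, the neutral medium disfavours retro-oxa-Michael opening, and no stereocentre is touched.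

**Step 7**
Reactants: 9 the (2S,4S)-chroman-4-ol
Product: 10 (2S)-7,8-bis(methoxymethoxy)-2,5-dimethyl-2-[(3E,7E)-4,8,12-trimethyltrideca-3,7,11-trien-1-yl]-2H-chromene
Conditions: Burgess reagent (MeO2CN(−)SO2N(+)Et3, 1.5 equiv), toluene, 50 °C, dark
Reagents that add atoms: none
Why: Burgess dehydration (syn-elimination of the sulfamate ester); the activated benzylic C4–O bond has β-hydrogens only on C3, and the non-acidic, low-temperature, light-free conditions should avoid both a free C4 cation that the first side-chain alkene could trap and reversible 6π ring opening of the chromene; the C4 stereocentre is deliberately destroyed.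

**Step 8**
Reactants: 10 the (2S)-2H-chromene
Product: 11 (2S)-7,8-bis(methoxymethoxy)-2,5-dimethyl-2-[(3E,7E)-4,8,12-trimethyltrideca-3,7,11-trien-1-yl]chroman
Conditions: H2 (1 atm), RhCl(PPh3)3 (10 mol%), toluene/EtOH 1:1, rt; stopped after 1 equiv H2
Reagents that add atoms: none
Why: Homogeneous hydrogenation with RhCl(PPh3)3 should reduce the cis-disubstituted, styrene-type C3=C4 bond much faster than the three trisubstituted side-chain alkenes; C2 is not involved.

**Step 9**
Reactants: 11 the bis-MOM chroman
Product: 12 (2S)-2,5-dimethyl-2-[(3E,7E)-4,8,12-trimethyltrideca-3,7,11-trien-1-yl]chroman-7,8-diol (CNP0122319.1)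
Conditions: HCl (1 M in MeOH), 0 °C → rt, argon, degassed solvent
Reagents that add atoms: none
Why: Acid-catalysed acetal exchange (methanolysis of aryl MOM ethers) should free the catechol under conditions that isolated trisubstituted alkenes tolerate, as in deprotections of polyprenylated phenols; the C2 ether stereocentre is inert.

**Compound list**
1 | 3,4,5-trimethoxytoluene | COc1cc(C)cc(OC)c1OC | starting material
2 | 2,3,4-trimethoxy-6-methylbenzaldehyde | O=Cc1c(C)cc(OC)c(OC)c1OC | intermediate
3 | 2,3,4-trihydroxy-6-methylbenzaldehyde | O=Cc1c(C)cc(O)c(O)c1O | intermediate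
4 | 2-hydroxy-3,4-bis(methoxymethoxy)-6-methylbenzaldehyde | O=Cc1c(C)cc(OCOC)c(OCOC)c1O | intermediate
5 | (2E,6E,10E)-geranylgeraniol, (2E,6E,10E)-3,7,11,15-tetramethylhexadeca-2,6,10,14-tetraen-1-ol | CC(C)=CCC/C(C)=C/CC/C(C)=C/CC/C(C)=C/CO | starting material
6 | (2E,6E,10E)-geranylgeranial | CC(C)=CCC/C(C)=C/CC/C(C)=C/CC/C(C)=C/C=O | intermediate
7 | 2-[(2S,4S)-4-hydroxy-7,8-bis(methoxymethoxy)-5-methyl-2-[(3E,7E)-4,8,12-trimethyltrideca-3,7,11-trien-1-yl]chroman-2-yl]acetaldehyde | CC(C)=CCC/C(C)=C/CC/C(C)=C/CC[C@@]1(CC=O)C[C@H](O)c2c(C)cc(OCOC)c(OCOC)c2O1 | intermediate (not isolated)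
8 | bridged lactol: hemiacetal of 7 between the C4 hydroxyl and the formyl group, (2S,4S) in chroman numbering, both anomers; a (2S,6S)-3,4-dihydro-2H,6H-2,6-methano-1,5-benzodioxocin-4-ol with 7-methyl, 9,10-bis(methoxymethoxy) and the 2-trienyl chain | CC(C)=CCC/C(C)=C/CC/C(C)=C/CC[C@@]12CC(O)O[C@@H](C1)c1c(C)cc(OCOC)c(OCOC)c1O2 | intermediate
9 | (2S,4S)-7,8-bis(methoxymethoxy)-2,5-dimethyl-2-[(3E,7E)-4,8,12-trimethyltrideca-3,7,11-trien-1-yl]chroman-4-ol (hydroxyl cis to the C2 methyl) | CC(C)=CCC/C(C)=C/CC/C(C)=C/CC[C@@]1(C)C[C@H](O)c2c(C)cc(OCOC)c(OCOC)c2O1 | intermediate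
10 | (2S)-7,8-bis(methoxymethoxy)-2,5-dimethyl-2-[(3E,7E)-4,8,12-trimethyltrideca-3,7,11-trien-1-yl]-2H-chromene | CC(C)=CCC/C(C)=C/CC/C(C)=C/CC[C@@]1(C)C=Cc2c(C)cc(OCOC)c(OCOC)c2O1 | intermediate
11 | (2S)-7,8-bis(methoxymethoxy)-2,5-dimethyl-2-[(3E,7E)-4,8,12-trimethyltrideca-3,7,11-trien-1-yl]chroman | CC(C)=CCC/C(C)=C/CC/C(C)=C/CC[C@@]1(C)CCc2c(C)cc(OCOC)c(OCOC)c2O1 | intermediate
12 | (2S)-2,5-dimethyl-2-[(3E,7E)-4,8,12-trimethyltrideca-3,7,11-trien-1-yl]chroman-7,8-diol | CC(C)=CCC/C(C)=C/CC/C(C)=C/CC[C@@]1(C)CCc2c(C)cc(O)c(O)c2O1 | target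

**Count**
Total steps: 9. Longest linear sequence: 8 steps (1 → 2 → 3 → 4 → 8 → 9 → 10 → 11 → 12); the enal branch is one step.

**Steps most likely to fail**

Step 5. Self-condensation of the enal through its dienamine may outrun the aldol addition to the doubly ortho-substituted, hydrogen-bonded aldehyde, or face discrimination in the oxa-Michael closure may be too low. The fallback sets out from 4 and returns at 9. Addition of MeMgBr (2.2 equiv, THF, 0 °C) to 4 should give the carbinol 1-[2-hydroxy-3,4-bis(methoxymethoxy)-6-methylphenyl]ethanol F1, which MnO2 oxidises to the ketone 1-[2-hydroxy-3,4-bis(methoxymethoxy)-6-methylphenyl]ethanone F2. A Kabbe condensation of F2 with commercial (5E,9E)-farnesylacetone (pyrrolidine, toluene, reflux) should then build the racemic 7,8-bis(methoxymethoxy)-2,5-dimethyl-2-[(3E,7E)-4,8,12-trimethyltrideca-3,7,11-trien-1-yl]chroman-4-one F3, with side chain and C2 methyl in place. Noyori transfer hydrogenation (RuCl[(S,S)-TsDPEN](p-cymene), HCO2H/Et3N) is expected to set C4 as (S) under catalyst control in both enantiomers of F3, which gives 9 together with the (2R,4S)-chroman-4-ol F4; the two diastereomers are to be separated by chromatography (preparative HPLC if needed). Compound 9 then continues with step 7, at the cost of half the material.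

Step 6. The aldehyde is available only through the small open-chain fraction of the lactol, so at the temperature needed, thermal retro-oxa-Michael opening of the β-aryloxy aldehyde (loss of configurational purity at C2) or dehydration at C4 may compete. The fallback sets out from 8 and returns at 11, bypassing steps 6–8. Oxidation of 8 (TEMPO, PhI(OAc)2, CH2Cl2) gives the bridged lactone F5. Li in NH3/THF at −78 °C should cleave its benzylic C4–O ester bond, which opens the bridge and removes the C4 oxygen in one operation, giving [(2S)-7,8-bis(methoxymethoxy)-5-methyl-2-[(3E,7E)-4,8,12-trimethyltrideca-3,7,11-trien-1-yl]chroman-2-yl]acetic acid F6. This acid is converted (N-hydroxypyridine-2-thione, DCC) into its 2-thioxopyridin-1(2H)-yl ester F7, and Barton decarboxylation of that ester with Bu3SnH and catalytic PhSeSePh gives 11; benzeneselenol formed in the flask donates hydrogen fast enough to outrun 5-exo closure onto the first chain alkene.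

Step 8. Hydrogen uptake at C3=C4 may be slow (quaternary C2 on one side, peri methyl on the other), so that saturation of the chain alkenes creeps in. The fallback sets out from 9 and returns at 11, skipping 10. Compound 9 is acylated with 4-methylbenzoyl chloride (Et3N, DMAP, CH2Cl2) to the (2S,4S)-chroman-4-yl 4-methylbenzoate F8, and SmI2/HMPA in THF at rt (Markó–Lam deoxygenation) should then cleave the benzylic C–O bond by single-electron reduction to give 11; the ester, not an alkene, accepts the electron, so the chain is not at risk.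

**Further compounds**
F1 | step 5 | 1-[2-hydroxy-3,4-bis(methoxymethoxy)-6-methylphenyl]ethanol (racemic) | CC(O)c1c(C)cc(OCOC)c(OCOC)c1O
F2 | step 5 | 1-[2-hydroxy-3,4-bis(methoxymethoxy)-6-methylphenyl]ethanone | CC(=O)c1c(C)cc(OCOC)c(OCOC)c1O
F3 | step 5 | racemic 7,8-bis(methoxymethoxy)-2,5-dimethyl-2-[(3E,7E)-4,8,12-trimethyltrideca-3,7,11-trien-1-yl]chroman-4-one | CC(C)=CCC/C(C)=C/CC/C(C)=C/CCC1(C)CC(=O)c2c(C)cc(OCOC)c(OCOC)c2O1
F4 | step 5 | (2R,4S)-7,8-bis(methoxymethoxy)-2,5-dimethyl-2-[(3E,7E)-4,8,12-trimethyltrideca-3,7,11-trien-1-yl]chroman-4-ol | CC(C)=CCC/C(C)=C/CC/C(C)=C/CC[C@]1(C)C[C@H](O)c2c(C)cc(OCOC)c(OCOC)c2O1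
F5 | step 6 | bridged lactone, the lactol carbon of 8 oxidised to C=O, (2S,4S) in chroman numbering | CC(C)=CCC/C(C)=C/CC/C(C)=C/CC[C@@]12CC(=O)O[C@@H](C1)c1c(C)cc(OCOC)c(OCOC)c1O2
F6 | step 6 | [(2S)-7,8-bis(methoxymethoxy)-5-methyl-2-[(3E,7E)-4,8,12-trimethyltrideca-3,7,11-trien-1-yl]chroman-2-yl]acetic acid | CC(C)=CCC/C(C)=C/CC/C(C)=C/CC[C@@]1(CC(=O)O)CCc2c(C)cc(OCOC)c(OCOC)c2O1
F7 | step 6 | 2-thioxopyridin-1(2H)-yl ester of F6 (Barton ester) | CC(C)=CCC/C(C)=C/CC/C(C)=C/CC[C@@]1(CC(=O)On2ccccc2=S)CCc2c(C)cc(OCOC)c(OCOC)c2O1
F8 | step 8 | (2S,4S)-7,8-bis(methoxymethoxy)-2,5-dimethyl-2-[(3E,7E)-4,8,12-trimethyltrideca-3,7,11-trien-1-yl]chroman-4-yl 4-methylbenzoate | CC(C)=CCC/C(C)=C/CC/C(C)=C/CC[C@@]1(C)C[C@H](OC(=O)c2ccc(C)cc2)c2c(C)cc(OCOC)c(OCOC)c2O1
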